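**Analysis of the target**

The target is a bicyclo[3.3.1]nonane-2,4,9-trione of the type B polyprenylated acylphloroglucinol class. Ring A (C1–C5 with C9) holds the enolised C2–C3–C4 diketone with the 3,4-dihydroxybenzoyl group on C3. Ring B (C5–C9 with C1) holds the C6 methylene, the C7 prenyl methine and the C8 gem-dimethyl carbon, and C9 is the bridging ketone. There are three stereocentres: the quaternary bridgeheads C1 (prenyl) and C5 (geranyl), which the one-carbon bridge locks to each other, and C7, whose prenyl group is exo (equatorial on a chair ring B, pointing away from ring A). Sensitive groups are the catechol (oxidation, base), four trisubstituted alkenes (no hydrogenation, strong acid or excess electrophilic halogen), and the bridgeheads, which are non-enolisable β-dicarbonyl carbons open to retro-Claisen cleavage by hard nucleophiles. The difficulty is to set two quaternary bridgeheads flanking C9, one of them next to quaternary C8, in one absolute sense on a skeleton with no heteroatom stereocentre to start from. The route rests on one feature of ring B: with its C8 gem-dimethyl carbon and C9 carbonyl it becomes a dimedone as soon as C6 is given a temporary carbonyl group. C5 is then the central carbon of that dimedone, and C1 and C7, both prenylated, are its two outer α-carbons, which are enantiotopic. A three-carbon unit on C5 (C4–C3–C2) can therefore be joined to either of them in an achiral molecule, and a chiral catalyst can make the choice.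

**Retrosynthetic reasoning**

Protecting groups (25 ⇒ 24 ⇒ 23). The catechol is carried as its bis-silyl ether and the C2 enol as a methyl ether, because neither the free catechol nor the enolised triketone tolerates the organolithium chemistry needed at C3. Fluoride and a soft SN2 demethylation remove them at the end.

C3–aroyl bond (23 ⇒ 19 + 22). In the vinylogous ester 19 both bridgeheads are quaternary, so C3–H is the only acidic hydrogen and acylation there is unambiguous. Cutting here keeps the catechol out of all earlier steps; the acid chloride 22 comes from 20 through the tris-silyl compound 21.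

C6 oxygen (19 ⇒ 18 ⇒ 17 ⇒ 16). The C6 methylene is traced back to a ketone. This costs three steps forward (reduction, thioacylation, radical deoxygenation), but it supplies the symmetry on which the route depends. C7 of 16 is traced to protonation of the C6 silyl enol ether 14; kinetic protonation is expected to pass through the epimer 15, so 16 must come from equilibration.

C2–O bond (14 ⇒ 13). The C2 methoxy group is traced to a vinylic bromide on a β-bromo enone, where addition–elimination by an alkoxide is easy.

C1–C2 bond, the key cut (13 ⇒ 12). Breaking C1–C2 turns C2/C3/C4 into a bromoalkynone on C5 and C1 into a silyl enol ether carbon. This cut is preferred over the C5 side because C5 is already quaternary in 12, which removes any regiochemical question. The gain is that 12 is achiral (mirror plane through C5 and C8), so the absolute configuration of C1 and C5 comes from the catalyst alone. Forward, a chiral digold catalyst has to direct one of two enantiotopic enol ethers onto the activated alkyne in a 6-endo sense.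

Enol ethers and bromoalkyne (12 ⇒ 11 ⇒ 10). The two O–Si bonds are cut last, because silyl enol ethers do not survive an electrophilic bromine source. The C–Br bond is traced to a C–Si bond, which keeps the alkyne terminus blocked during the earlier carbanion chemistry.

C5–geranyl bond (10 ⇒ 8 + 9). The quaternary centre is formed by allylating the enolised triketone 8 at its central carbon. Palladium catalysis is chosen because O-allylated material is returned to the ion pair and only C-allylation is irreversible.

C5–acyl bond (8 ⇒ 4 + 6). Acylation precedes geranylation because a 2-unsubstituted 1,3-dione is C-acylated reliably via its enol ester 7, whereas a 2-alkyl dione stops at the enol ester. The acid 6 comes from the silylacetylene 5.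

Outer prenyl groups (4 ⇒ 3 ⇒ 1 + 2). Both are introduced by dianion alkylation of the dione, which reaches the outer α-carbons directly and keeps the central carbon free.

**Alternatives that were turned down**

Alternative 1: Ring A is cut at both C2–C3 and C3–C4. C3 and its aroyl group would come from the methyl group of the aryl methyl ketone A3, and C2 and C4 from the two carbonyl carbons of the bridged anhydride A2 built on ring B. Forward, the lithium enolate of A3 opens A2 (C2–C3), the freed carboxylate is activated in the same flask as an acyl imidazolide, and the diketonate carbon closes ring A (C3–C4) to give A1, which is identical with 24 and one desilylation from the target.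
- For: it is convergent, the aroyl group arrives with C3, the opening regiochemistry does not matter because both modes lead to A1, and both bond formations are known Claisen-type acylations.
- Against: all three stereocentres, including both quaternary bridgeheads each carrying a carboxyl carbon next to C8, must already be present in enantiopure A2, for which no short asymmetric entry is apparent. The opened intermediate is also a β-keto carboxylate at C9, prone to decarboxylation and retro-Claisen cleavage.
- Comparison: this alternative is stronger in end-game economy and in the certainty of its key step. The chosen route offers instead a precursor made from dimedone in six linear steps whose stereochemistry is set catalytically.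

Alternative 2: Ring B is closed on a finished ring A by cutting C5–C6 and C6–C7, with C6 coming from formaldehyde. Forward, a chiral diarylprolinol silyl ether condenses the pendant aldehyde of the achiral trione A5 with formaldehyde to a 2-substituted acrolein, and one of the two enantiotopic ring methylenes adds to it to give A4.
- For: it is also a desymmetrisation of an achiral precursor, it is metal-free and cheap, and it sets C1, C5 and C7 while closing ring B.
- Against: the choice between enantiotopic carbons must be transmitted from an iminium or enamine several atoms away; α-substituted acroleins are poor iminium partners; and C7 is set by protonation next to an epimerisable aldehyde. A4 then lacks most of the target: C5 carries hydrogen (bridgehead geranylation between two carbonyls), C7 carries a formyl group that needs homologation before olefination, and C3 is unsubstituted.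
- Comparison: it matches the chosen route in concept and beats it in catalyst cost. The chosen route has every skeletal carbon except the aroyl group in place before the key step.

Alternative 3: Ring B is closed by cutting C1–C8. Forward, trimethylsilyl triflate opens the epoxide of the Birch-type diene A7 at its tertiary carbon toward one enol ether carbon, which forms C1–C8 and the C9 ketone and gives A6.
- For: this cationic closure onto a dimethoxycyclohexadiene is an established reaction type for this ring system, it forms the most congested bond directly, and the absolute configuration comes from a reliably made enantiopure epoxide.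
- Against: the activated epoxide sits beside the nucleophilic geranyl alkenes, which invites polyene cyclisation. A6 also needs a long end game: the C7 hydroxyl must become an exo prenyl group, C1 (the bridgehead beside the gem-dimethyl carbon) must be prenylated, C2 must be oxidised to a carbonyl, and C3 must be aroylated.
- Comparison: it is stronger on precedent and on certainty of enantiocontrol. The chosen route needs only oxygen adjustments (C2 bromide to oxygen, C6 deletion) and one acylation after its key step.

Key step: step 8

**Remarks on the chemistry**

- The sense of induction of the chiral gold complex cannot be derived from first principles. It is to be established on the first run.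
- The enolised triketones 8, 24 and 25 are tautomeric mixtures; one tautomer is drawn.
- Compounds 3, 4, 7, 8, 10 and 11 are racemic or diastereomeric mixtures at the prenyl-bearing ring carbons, which become sp2 in 12.
- Transient metalated species (enolates, acetylides, vinylgold, vinyllithium) are treated as mechanism and carry no number.
- Monocyclic compounds are named with dimedone numbering. In the bicyclic numbering, dimedone C2 becomes C5, the ring carbonyl carbons become C6 and C9, the outer α-carbons C7 and C1, and the gem-dimethyl carbon C8.

**Route**

Step 1
Reactants: 1 dimedone; 2 prenyl bromide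
Product: 3 4-prenyldimedone (racemic)
Conditions: LDA (2.2 equiv), THF–HMPA, −78 to 0 °C; 2, −78 °C to rt; aq. HCl
Reagents that add atoms: none
Why: Dianion alkylation of a cyclic 1,3-dione: the second deprotonation takes place at an outer α-carbon, and this more basic carbanion, not the delocalised central carbon, is alkylated by the allylic bromide. The new stereocentre is racemic and is erased in step 7.

Step 2
Reactants: 3 4-prenyldimedone; 2 prenyl bromide
Product: 4 4,6-diprenyldimedone (cis/trans mixture)
Conditions: LDA (2.2 equiv), THF–HMPA, −78 to 0 °C; 2, −78 °C to rt; aq. HCl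
Reagents that add atoms: none
Why: Second dianion alkylation; deprotonation should prefer the free outer methylene over the prenyl-bearing methine, so the second prenyl group enters at the other outer carbon. Both stereocentres become enol ether carbons later, so the diastereomer mixture is of no consequence.

Step 3
Reactants: 5 (triisopropylsilyl)acetylene
Product: 6 3-(triisopropylsilyl)propynoic acid
Conditions: n-BuLi, THF, −78 °C; CO2; aq. HCl
Reagents that add atoms: carbon dioxide, O=C=O
Why: Carboxylation of a lithium acetylide. The bulky silyl group is chosen so that the later ynone resists conjugate addition at its terminus.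

Step 4
Reactants: 4 4,6-diprenyldimedone; 6 3-(triisopropylsilyl)propynoic acid
Product: 8 2-[3-(triisopropylsilyl)propynoyl]-4,6-diprenyldimedone (enolised triketone), via enol ester 7 (not isolated)
Conditions: DCC, DMAP, CH2Cl2, 0 °C to rt
Reagents that add atoms: none
Why: Carbodiimide esterification gives the enol ester, which DMAP converts by O-to-C acyl migration (acylpyridinium–enolate ion pair) into the hydrogen-bonded enolised triketone, the thermodynamic product. The triisopropylsilyl group shields the alkyne terminus from oxa-Michael closure to a pyranone.

Step 5
Reactants: 8 enolised triketone; 9 geranyl bromide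
Product: 10 2-geranyl-2-[3-(triisopropylsilyl)propynoyl]-4,6-diprenyl-5,5-dimethylcyclohexane-1,3-dione (diastereomer mixture)
Conditions: Pd(PPh3)4 (5 mol%), K2CO3, THF, 25–40 °C
Reagents that add atoms: none
Why: Tsuji–Trost allylation of a highly acidic cyclic triketone: the triketonate attacks the (π-geranyl)palladium cation at its unsubstituted terminus, which gives the linear E chain. O-Allylated material re-ionises under zerovalent palladium, so the irreversible C–C bond formation at the central carbon should drain the mixture toward 10.

Step 6
Reactants: 10 silyl ynone
Product: 11 2-(3-bromopropynoyl)-2-geranyl-4,6-diprenyl-5,5-dimethylcyclohexane-1,3-dione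
Conditions: AgF (1.2 equiv), NBS (1.05 equiv), MeCN, 0 °C to rt, dark
Reagents that add atoms: N-bromosuccinimide, O=C1CCC(=O)N1Br
Why: Silver-mediated desilylative bromination: fluoride takes the silyl group and the silver acetylide is brominated faster than any alkene. One equivalent of the bromine source, cold and in the dark, should leave the four trisubstituted alkenes untouched.

Step 7
Reactants: 11 bromoalkynone
Product: 12 achiral bis(tert-butyldimethylsilyl enol ether) of 2-(3-bromopropynoyl)-2-geranyl-4,6-diprenyldimedone
Conditions: TBSOTf (3 equiv), i-Pr2NEt (4 equiv), CH2Cl2, −78 to 0 °C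
Reagents that add atoms: tert-butyldimethylsilyl trifluoromethanesulfonate, CC(C)(C)[Si](C)(C)OS(=O)(=O)C(F)(F)F
Why: Soft enolisation with a silyl triflate and a hindered amine: each ring ketone has a single α-hydrogen because the central carbon is quaternary, so only the outward tetrasubstituted enol ethers can form, and every diastereomer of 11 gives the same achiral diene. A non-nucleophilic base is used because the bromoalkynone is an acceptor for nucleophilic amines.

Step 8
Reactants: 12 achiral bis-silyl enol ether
Product: 13 2-bromo-6-(tert-butyldimethylsilyloxy)-5-geranyl-8,8-dimethyl-1,7-diprenylbicyclo[3.3.1]nona-2,6-diene-4,9-dione, C1 and C5 as in 25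
Conditions: DTBM-SEGPHOS(AuCl)2 (5 mol%, the enantiomer that delivers 13), AgSbF6 (10 mol%), water-saturated CH2Cl2, −30 °C
Reagents that add atoms: none
Why: Proposed new method: cationic monovalent gold, released from the digold chloride by AgSbF6, binds the bromoalkyne; the C1 carbon of one silyl enol ether attacks the distal alkyne carbon C2 anti to gold, water takes the silyl group from the resulting silyloxocarbenium ion (giving the C9 ketone), and protodeauration at C3 leaves the C2-bromo enone. The closest known reaction types are the gold-catalysed 6-endo-dig carbocyclisation of cyclic silyl enol ethers onto tethered alkynones and bromoalkynes to bicyclo[3.3.1]nonenones, and enantioselective silyl enol ether–alkyne cyclisations with chiral bisphosphine digold chlorides; new is the use of such a catalyst to choose between two enantiotopic enol ethers. Ring A (C1–C2–C3–C4–C5–C9) closes in the 6-endo-dig mode by forming C1–C2. C1 and C5 become stereocentres in the same event: the substrate has a mirror plane through C5 and C8, so their absolute configuration is decided only by which enol ether the chiral complex brings to the alkyne, and their relative configuration is fixed by the bridge. Three selectivities are needed: enantiotopic-group selection (catalyst), 6-endo over 5-exo closure (the ynone is polarised for attack at the carbon remote from the carbonyl group, and C5 is quaternary so the tether cannot enolise), and a single cyclisation (there is only one alkyne, and the second enol ether survives as a hindered tetrasubstituted silyl ether). The bromine stays on C2 as the handle for the oxygen the target carries there.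

Step 9
Reactants: 13 bromo enone
Product: 14 6-(tert-butyldimethylsilyloxy)-5-geranyl-2-methoxy-8,8-dimethyl-1,7-diprenylbicyclo[3.3.1]nona-2,6-diene-4,9-dione
Conditions: NaOMe (1.5 equiv), MeOH–THF, −20 to 0 °C
Reagents that add atoms: sodium methoxide, [Na+].[O-]C
Why: Addition–elimination (vinylic substitution) at the β-carbon of the β-bromo enone gives the vinylogous ester. It is run cold and before the silyl enol ether is cleaved, so that C5 never carries three free carbonyl groups in the presence of methoxide.

Step 10
Reactants: 14 methoxy enone silyl enol ether
Product: 16 5-geranyl-2-methoxy-8,8-dimethyl-1-prenyl-7-exo-prenylbicyclo[3.3.1]non-2-ene-4,6,9-trione, via C7-epimeric ketone 15 (not isolated)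
Conditions: HF·pyridine, THF, 0 °C to rt; then DBU (0.3 equiv), toluene, 50 °C
Reagents that add atoms: none
Why: Acid-mediated protodesilylation gives the C6 ketone; protonation from the open exo face would first place the prenyl group endo (15). Enolisation toward C7, the only enolisable position, should then equilibrate to the exo (equatorial) epimer, in which ring B keeps its chair, whereas the endo epimer needs a boat with eclipsing along C8–C1. C7 is thus set under thermodynamic control.

Step 11
Reactants: 16 C6 ketone
Product: 17 C6 carbinol of 16 (6-hydroxy compound; C6 configuration not controlled and immaterial)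
Conditions: NaBH4, CeCl3·7H2O, MeOH–THF, −60 °C; AcOH quench
Reagents that add atoms: none
Why: Luche-type reduction of the only unconjugated, non-bridging ketone: C9 is flanked by two quaternary bridgeheads and C4 is a vinylogous ester carbonyl. The cold, cerium-buffered medium and acidic quench avoid alkoxide-induced retro-aldol opening of ring B.

Step 12
Reactants: 17 C6 carbinol
Product: 18 O-phenyl thionocarbonate of 17
Conditions: PhOC(S)Cl, pyridine, DMAP, CH2Cl2, rt
Reagents that add atoms: O-phenyl chlorothionoformate, S=C(Cl)Oc1ccccc1
Why: Thioacylation of the secondary alcohol under weakly basic conditions (no alkoxide, hence no retro-aldol) prepares the Barton–McCombie deoxygenation.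

Step 13
Reactants: 18 thionocarbonate
Product: 19 5-geranyl-2-methoxy-8,8-dimethyl-1-prenyl-7-exo-prenylbicyclo[3.3.1]non-2-ene-4,9-dione
Conditions: Bu3SnH (0.5 M), (PhSe)2 (10 mol%), AIBN, benzene, 80 °C
Reagents that add atoms: none
Why: Barton–McCombie deoxygenation. The alkenes within reach of the secondary C6 radical offer only four-membered or endo cyclisation modes, and fast hydrogen transfer from benzeneselenol formed in situ should outrun a 1,2-acyl shift from C5 (Dowd–Beckwith rearrangement). C7 is not touched.

Step 14
Reactants: 20 3,4-dihydroxybenzoic acid
Product: 21 tert-butyldimethylsilyl 3,4-bis(tert-butyldimethylsilyloxy)benzoate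
Conditions: TBSCl (3.5 equiv), imidazole, DMF, rt
Reagents that add atoms: tert-butyldimethylsilyl chloride, CC(C)(C)[Si](C)(C)Cl
Why: Exhaustive silylation of the acid and both phenols; the silyl ester is the handle for the next step.

Step 15
Reactants: 21 tris-silyl compound
Product: 22 3,4-bis(tert-butyldimethylsilyloxy)benzoyl chloride
Conditions: (COCl)2, DMF (cat.), CH2Cl2, 0 °C to rt
Reagents that add atoms: oxalyl chloride, O=C(Cl)C(=O)Cl
Why: Silyl esters are converted directly into acid chlorides by oxalyl chloride with catalytic DMF (Vilsmeier-type activation), releasing the silyl chloride, so no hydrogen chloride endangers the aryl silyl ethers.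

Step 16
Reactants: 19 bicyclic vinylogous ester; 22 aroyl chloride
Product: 23 3-[3,4-bis(tert-butyldimethylsilyloxy)benzoyl] derivative of 19
Conditions: LDA (1.3 equiv), THF, −78 °C; 22, −78 to −20 °C
Reagents that add atoms: none
Why: Vinylic deprotonation of the vinylogous ester at C3, the only acidic position now that both bridgeheads are quaternary, followed by C-acylation of the vinyllithium. This is the usual late C3 acylation of bicyclo[3.3.1]nonane vinylogous esters.

Step 17
Reactants: 23 C3-aroyl methyl ether
Product: 24 bis(tert-butyldimethylsilyl) ether of the target (enolised triketone)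
Conditions: LiCl, DMSO, 120 °C, argon; mild acidic work-up
Reagents that add atoms: none
Why: SN2 demethylation of the doubly activated vinylogous ester by chloride (Krapcho-type) gives the triketonate without a carbonyl-attacking nucleophile. Any aryl silyl ether lost at this temperature does not matter, because step 18 removes both.

Step 18
Reactants: 24 bis-silyl ether
Product: 25 target, CNP0160101.3
Conditions: Et3N·3HF, THF, rt, argon
Reagents that add atoms: none
Why: Fluoride cleavage of the aryl silyl ethers under buffered, non-basic conditions, which should protect the catechol from air oxidation and the alkenes from acid-induced cyclisation.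

**Compound list**

1 | dimedone (5,5-dimethylcyclohexane-1,3-dione) | CC1(C)CC(=O)CC(=O)C1 | starting material
2 | prenyl bromide (1-bromo-3-methylbut-2-ene) | CC(C)=CCBr | starting material
3 | 4-prenyldimedone, 5,5-dimethyl-4-(3-methylbut-2-en-1-yl)cyclohexane-1,3-dione, racemic | CC(C)=CCC1C(=O)CC(=O)CC1(C)C | intermediate
4 | 4,6-diprenyldimedone, cis/trans mixture | CC(C)=CCC1C(=O)CC(=O)C(CC=C(C)C)C1(C)C | intermediate
5 | (triisopropylsilyl)acetylene | C#C[Si](C(C)C)(C(C)C)C(C)C | starting material
6 | 3-(triisopropylsilyl)propynoic acid | OC(=O)C#C[Si](C(C)C)(C(C)C)C(C)C | intermediate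
7 | enol ester, 5,5-dimethyl-3-oxo-4,6-diprenylcyclohex-1-en-1-yl 3-(triisopropylsilyl)propynoate | O=C1C=C(OC(=O)C#C[Si](C(C)C)(C(C)C)C(C)C)C(CC=C(C)C)C(C)(C)C1CC=C(C)C | intermediate (not isolated)
8 | 2-[3-(triisopropylsilyl)propynoyl]-4,6-diprenyldimedone, enol form | CC(C)=CCC1C(=O)C(C(=O)C#C[Si](C(C)C)(C(C)C)C(C)C)=C(O)C(CC=C(C)C)C1(C)C | intermediate
9 | geranyl bromide, (2E)-1-bromo-3,7-dimethylocta-2,6-diene | CC(C)=CCC/C(C)=C/CBr | starting material
10 | 2-geranyl-2-[3-(triisopropylsilyl)propynoyl]-4,6-diprenyl-5,5-dimethylcyclohexane-1,3-dione | CC(C)=CCC/C(C)=C/CC1(C(=O)C#C[Si](C(C)C)(C(C)C)C(C)C)C(=O)C(CC=C(C)C)C(C)(C)C(CC=C(C)C)C1=O | intermediate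
11 | 2-(3-bromopropynoyl)-2-geranyl-4,6-diprenyl-5,5-dimethylcyclohexane-1,3-dione | CC(C)=CCC/C(C)=C/CC1(C(=O)C#CBr)C(=O)C(CC=C(C)C)C(C)(C)C(CC=C(C)C)C1=O | intermediate
12 | achiral bis(tert-butyldimethylsilyl enol ether) of 11 (cyclohexa-1,4-diene, mirror plane through the acyl-bearing carbon and the gem-dimethyl carbon) | CC(C)=CCC/C(C)=C/CC1(C(=O)C#CBr)C(O[Si](C)(C)C(C)(C)C)=C(CC=C(C)C)C(C)(C)C(CC=C(C)C)=C1O[Si](C)(C)C(C)(C)C | intermediate
13 | bicyclic C2-bromo enone with C6 silyl enol ether, C1 and C5 as in 25 | CC(C)=CCC/C(C)=C/C[C@]12C(O[Si](C)(C)C(C)(C)C)=C(CC=C(C)C)C(C)(C)[C@](CC=C(C)C)(C(Br)=CC1=O)C2=O | intermediate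
14 | bicyclic C2-methoxy enone with C6 silyl enol ether | CC(C)=CCC/C(C)=C/C[C@]12C(O[Si](C)(C)C(C)(C)C)=C(CC=C(C)C)C(C)(C)[C@](CC=C(C)C)(C(OC)=CC1=O)C2=O | intermediate
15 | C6 ketone with endo C7 prenyl (C7 epimer of 16) | CC(C)=CCC/C(C)=C/C[C@]12C(=O)[C@H](CC=C(C)C)C(C)(C)[C@](CC=C(C)C)(C(OC)=CC1=O)C2=O | intermediate (not isolated)
16 | C6 ketone with exo C7 prenyl | CC(C)=CCC/C(C)=C/C[C@]12C(=O)[C@@H](CC=C(C)C)C(C)(C)[C@](CC=C(C)C)(C(OC)=CC1=O)C2=O | intermediate
17 | C6 carbinol of 16, C6 configuration unassigned | CC(C)=CCC/C(C)=C/C[C@]12C(O)[C@@H](CC=C(C)C)C(C)(C)[C@](CC=C(C)C)(C(OC)=CC1=O)C2=O | intermediate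
18 | O-phenyl thionocarbonate of 17, C6 configuration unassigned | CC(C)=CCC/C(C)=C/C[C@]12C(OC(=S)Oc3ccccc3)[C@@H](CC=C(C)C)C(C)(C)[C@](CC=C(C)C)(C(OC)=CC1=O)C2=O | intermediate
19 | 5-geranyl-2-methoxy-8,8-dimethyl-1-prenyl-7-exo-prenylbicyclo[3.3.1]non-2-ene-4,9-dione | CC(C)=CCC/C(C)=C/C[C@]12C[C@@H](CC=C(C)C)C(C)(C)[C@](CC=C(C)C)(C(OC)=CC1=O)C2=O | intermediate
20 | 3,4-dihydroxybenzoic acid | O=C(O)c1ccc(O)c(O)c1 | starting material
21 | tert-butyldimethylsilyl 3,4-bis(tert-butyldimethylsilyloxy)benzoate | CC(C)(C)[Si](C)(C)OC(=O)c1ccc(O[Si](C)(C)C(C)(C)C)c(O[Si](C)(C)C(C)(C)C)c1 | intermediate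
22 | 3,4-bis(tert-butyldimethylsilyloxy)benzoyl chloride | O=C(Cl)c1ccc(O[Si](C)(C)C(C)(C)C)c(O[Si](C)(C)C(C)(C)C)c1 | intermediate
23 | C3-aroylated methyl ether (bis-silyl catechol) | CC(C)=CCC/C(C)=C/C[C@]12C[C@@H](CC=C(C)C)C(C)(C)[C@](CC=C(C)C)(C(OC)=C(C(=O)c3ccc(O[Si](C)(C)C(C)(C)C)c(O[Si](C)(C)C(C)(C)C)c3)C1=O)C2=O | intermediate
24 | bis(tert-butyldimethylsilyl) ether of the target | CC(C)=CCC/C(C)=C/C[C@]12C[C@@H](CC=C(C)C)C(C)(C)[C@](CC=C(C)C)(C(=O)C(C(=O)c3ccc(O[Si](C)(C)C(C)(C)C)c(O[Si](C)(C)C(C)(C)C)c3)=C1O)C2=O | intermediate
25 | CNP0160101.3 | CC(C)=CCC/C(C)=C/C[C@]12C[C@@H](CC=C(C)C)C(C)(C)[C@](CC=C(C)C)(C(=O)C(C(=O)c3ccc(O)c(O)c3)=C1O)C2=O | target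

**Step count and risk**

Total: 18 steps. Longest linear sequence: 15 steps (1, 2, 4–13, 16–18, from dimedone); steps 3, 14 and 15 are side branches.

Least certain steps:

Step 8 (key step, proposed new method). The most likely failure is poor discrimination between the two enantiotopic enol ethers. The nucleophile attacks anti to gold, so the chiral ligand sits on the far side of the alkyne from the bond being formed, and the two arms differ only in their relation to that distant pocket. Further threats are acid- or silver-promoted background cyclisation (racemic) and premature hydrolysis of an enol ether in the wet medium. Fallback with known chemistry, setting out from 12 and returning at 13: the achiral complex [JohnPhosAu(NCMe)]SbF6 in wet acetone performs the known racemic 6-endo-dig carbocyclisation. It gives 13 together with its mirror-image bromo enone F1, and the enantiomers are separated by preparative HPLC on a chiral stationary phase, at the cost of half the material.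

Step 5. Allylation may stop at oxygen, or the enolate oxygen may close onto the ynone. The triketonate is a weak, hindered carbon nucleophile, and the long-lived π-allyl complex can also erode the E geometry of the geranyl group. Fallback, setting out from 4 and 9 and returning at 10, with the order of the two C5 substituents reversed:
- 4 is C-geranylated under the same palladium conditions (routine for a simple 1,3-dione) to 2-geranyl-4,6-diprenyldimedone F2.
- F2 is converted with TMSCl and Et3N into its trimethylsilyl enol ether F3.
- F3 undergoes a Mukaiyama aldol addition with commercial 3-(triisopropylsilyl)propynal and BF3·OEt2 at −78 °C, which forms the C5–C4 bond at the alcohol level and gives the propargylic alcohol F4.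
- F4 is oxidised with Dess–Martin periodinane to 10.

Step 9. Methoxide may attack a carbonyl group flanking C5 and open the bicycle by retro-Claisen cleavage, or may cleave the silyl enol ether early and so expose a tri-acyl carbon to base. Fallback, setting out from 13 and returning at 14, which avoids alkoxide:
- Miyaura borylation of the vinyl bromide (B2pin2, PdCl2(dppf), KOAc, dioxane, 80 °C) gives the C2 pinacol boronate F5.
- Oxidation with NaBO3·4H2O in aqueous THF gives the C2-hydroxy enone F6.
- O-Methylation with trimethylsilyldiazomethane in methanol–toluene gives 14, separated from the regioisomeric C4 methyl enol ether F7.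

Step 1 (and likewise step 2). Dianion formation may be incomplete, or alkylation may occur at the central carbon or at oxygen, because the monoanion is poorly soluble and the second deprotonation is slow. Fallback, setting out from 1 and returning at 3, by Stork–Danheiser alkylation:
- 1 is converted with methanol and TsOH into 3-methoxy-5,5-dimethylcyclohex-2-en-1-one F8.
- Kinetic deprotonation with LDA and alkylation with 2 gives the 6-prenyl vinylogous ester F9.
- Aqueous HCl in THF hydrolyses F9 to 3.

**Further compounds**

F1 | step 8 | mirror-image bromo enone (enantiomer of 13) | CC(C)=CCC/C(C)=C/C[C@@]12C(O[Si](C)(C)C(C)(C)C)=C(CC=C(C)C)C(C)(C)[C@@](CC=C(C)C)(C(Br)=CC1=O)C2=O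
F2 | step 5 | 2-geranyl-4,6-diprenyldimedone | CC(C)=CCC/C(C)=C/CC1C(=O)C(CC=C(C)C)C(C)(C)C(CC=C(C)C)C1=O
F3 | step 5 | 2-geranyl-5,5-dimethyl-4,6-diprenyl-3-(trimethylsilyloxy)cyclohex-2-en-1-one | CC(C)=CCC/C(C)=C/CC1=C(O[Si](C)(C)C)C(CC=C(C)C)C(C)(C)C(CC=C(C)C)C1=O
F4 | step 5 | 2-geranyl-2-[1-hydroxy-3-(triisopropylsilyl)prop-2-yn-1-yl]-4,6-diprenyl-5,5-dimethylcyclohexane-1,3-dione | CC(C)=CCC/C(C)=C/CC1(C(O)C#C[Si](C(C)C)(C(C)C)C(C)C)C(=O)C(CC=C(C)C)C(C)(C)C(CC=C(C)C)C1=O
F5 | step 9 | C2 pinacol boronate corresponding to 13 | CC(C)=CCC/C(C)=C/C[C@]12C(O[Si](C)(C)C(C)(C)C)=C(CC=C(C)C)C(C)(C)[C@](CC=C(C)C)(C(B3OC(C)(C)C(C)(C)O3)=CC1=O)C2=O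
F6 | step 9 | C2-hydroxy enone (enolised 2,4-dione) with C6 silyl enol ether | CC(C)=CCC/C(C)=C/C[C@]12C(O[Si](C)(C)C(C)(C)C)=C(CC=C(C)C)C(C)(C)[C@](CC=C(C)C)(C(O)=CC1=O)C2=O
F7 | step 9 | regioisomeric C4 methyl enol ether of 14 | CC(C)=CCC/C(C)=C/C[C@]12C(O[Si](C)(C)C(C)(C)C)=C(CC=C(C)C)C(C)(C)[C@](CC=C(C)C)(C(=O)C=C1OC)C2=O
F8 | step 1 | 3-methoxy-5,5-dimethylcyclohex-2-en-1-one | COC1=CC(=O)CC(C)(C)C1
F9 | step 1 | 3-methoxy-5,5-dimethyl-6-(3-methylbut-2-en-1-yl)cyclohex-2-en-1-one | COC1=CC(=O)C(CC=C(C)C)C(C)(C)C1
A1 | alternative 1 | bis(tert-butyldimethylsilyl) ether of the target | CC(C)=CCC/C(C)=C/C[C@]12C[C@@H](CC=C(C)C)C(C)(C)[C@](CC=C(C)C)(C(=O)C(C(=O)c3ccc(O[Si](C)(C)C(C)(C)C)c(O[Si](C)(C)C(C)(C)C)c3)=C1O)C2=O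
A2 | alternative 1 | bridged anhydride of ring B (3-oxabicyclo[3.3.1]nonane-2,4,9-trione with C1 prenyl, C5 geranyl, C7 exo prenyl, C8 gem-dimethyl) | CC(C)=CCC/C(C)=C/C[C@]12C[C@@H](CC=C(C)C)C(C)(C)[C@](CC=C(C)C)(C(=O)OC1=O)C2=O
A3 | alternative 1 | 3,4-bis(tert-butyldimethylsilyloxy)acetophenone | CC(=O)c1ccc(O[Si](C)(C)C(C)(C)C)c(O[Si](C)(C)C(C)(C)C)c1
A4 | alternative 2 | 8,8-dimethyl-1-prenylbicyclo[3.3.1]nonane-2,4,9-trione with exo C7 aldehyde and C5 hydrogen | O=C1[C@H]2C[C@@H](C=O)C(C)(C)[C@]1(CC=C(C)C)C(=O)CC2=O
A5 | alternative 2 | 2-(2-methyl-4-oxobutan-2-yl)-2-prenylcyclohexane-1,3,5-trione | CC(C)=CCC1(C(C)(C)CC=O)C(=O)CC(=O)CC1=O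
A6 | alternative 3 | bicyclo[3.3.1]nonenone with C7 hydroxyl, C4 methyl enol ether and C1 hydrogen | CC(C)=CCC/C(C)=C/C[C@]12C[C@@H](O)C(C)(C)[C@H](CC=C1OC)C2=O
A7 | alternative 3 | 6-geranyl-1,5-dimethoxy-6-[(3,3-dimethyloxiran-2-yl)methyl]cyclohexa-1,4-diene | COC1=CCC=C(OC)C1(C/C=C(\C)CCC=C(C)C)C[C@@H]1C(C)(C)O1
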